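- The vessel held a catalyst charge and a smaller impurity charge, and before running it I wanted to know which given numbers the questions below really depended on.

starting material 2.0 M; coupling partner 1.00 M; free catalyst 20 mM; impurity 9.0 mM

    starting material + free catalyst ⇌ catalyst intermediate A (K1 = 0.22 M⁻¹, k1 = 51 M⁻¹ min⁻¹)
    free catalyst + impurity → spent catalyst (k2 = 140 M⁻¹ min⁻¹)
    starting material + catalyst intermediate A ⇌ idle complex, settled at all times (K3 = 0.79 M⁻¹)
    coupling partner + catalyst intermediate A → catalyst intermediate B (k4 = 11 M⁻¹ min⁻¹)
    catalyst intermediate B → free catalyst + product (k5 = 6.2 min⁻¹)

- the form that holds most of the catalyst when 10% of the starting material are converted (idle complex / catalyst intermediate A / spent catalyst / catalyst intermediate B / free catalyst)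
- its share of the catalyst then
- factor on the rate of making product when 10% of the starting material are converted if free catalyst is charged twice over
- factor on the rate when 10% of the starting material are converted if free catalyst is charged at 200 mM instead

- I looked for the working catalyst, the catalyst charge less the impurity charge, since each impurity takes one free catalyst for good, and the charges came first: a percent of error in c(impurity) moved it by 0.818 percent, and a percent in c(free catalyst) by 1.82 percent.
- The capture constant, the binding equilibrium constant and the coupling constant mattered less, and they enter together: the way back from catalyst intermediate A (232 min⁻¹) outran coupling (11.0 min⁻¹), so I held that binding at balance, free catalyst cancelled from capture over coupling, and with charge concentrations the logarithm of c(impurity) fell by 5.79 by the conversion asked about, leaving 0.306% of its charge.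
- On paper, with the capture constant at 0.5 of its value, the impurity left came to 4.54% of the working catalyst, and as c(starting material) and c(coupling partner) fell, the comparison tilted further toward capture.
- The idle-complex constant, the release constant and the forward binding constant stayed out of that exponent; the first two share the working catalyst among its forms.
- So I committed to 11.0 mM of working catalyst, the catalyst charge less the impurity charge, and at equal conversion I took the rate factors as ratios of working catalyst, 2.82 and 17.4.
- I put spent catalyst at 45.0% of the catalyst, more than the 18.9% I reckoned for free catalyst at charge concentrations, so I named it the form holding most of the catalyst, though it stood outside the working round and was no resting state of that round.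
- By the same reckoning, free catalyst held more than catalyst intermediate A, catalyst intermediate B or idle complex.
- The forecast, with an exponent of 6.8 where mine was 5.79, reasoned that “the impurity is essentially gone” and gave spent catalyst at 45% (43% to 46%), a factor of 2.8 (2.65 to 2.95) and a factor of 16.8 (15.3 to 18.2).
- The flask reached the conversion at 10.7 min with spent catalyst at 45.0%, and the factors were 2.86 and 17.2; the thing to watch is the early capture, since after 4.00 min the flask already held 42.3% of its catalyst as spent catalyst, with 5.96% of the impurity left.
- Working catalyst read this flask's share as 45.0% against 45.0%, and on the flask charged at 200 mM its ratio of 17.4 stood beside the 17.2 found there. Capture was a part of the lost rate: in the same run with that path taken away, the rate at that conversion was 1.83 times the actual one, beside a charge over working catalyst of 1.82. Taking the path away also moved the apparent order in free catalyst from 1.8 to 1.0.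

The numbers of this flask were set for the occasion; the rest is arithmetic.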